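## Retrosynthetic overview

1. Target 16 ⇐ tetrasilyl ether 15 by fluoride desilylation in the same flask.
2. 15 ⇐ achiral triarylethylene triol 14. The dihydrofuran ring, the only ring made in the route, is closed last through the O1–C2 bond by a catalytic asymmetric hydroalkoxylation that sets C2 and C3.
3. 14 ⇐ 12 (MOM removal) ⇐ aryllithium of fragment 1 (protected resveratrol 3) + fragment 2 (ketone 9), by addition and elimination (C3–C3a bond).
4. 9 ⇐ acetophenone 6 + aryl bromide 8 by ketone α-arylation; 3 ⇐ resveratrol 1.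
5. All four benzene rings are bought.

Labels: ring A = 2,4-dioxygenated phenyl on C2; ring B = 3,5-dioxygenated phenyl on C3; ring C = benzo ring of the benzofuran; ring D = 4-hydroxyphenyl of the styryl group. MOM = methoxymethyl, TBS = tert-butyldimethylsilyl, TMS = trimethylsilyl.

Assumption: the target is the 2,3-trans (2S,3S) isomer encoded by the SMILES. The sense of induction of the chiral acid in step 7 must be fixed by experiment, so whichever antipode delivers (2S,3S) is used.

## Route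

Step 1
Reactants: 1 resveratrol; 2 chloromethyl methyl ether
Product: 3 (E)-1,3-bis(methoxymethoxy)-5-{2-[4-(methoxymethoxy)phenyl]ethenyl}benzene (fragment 1)
Conditions: NaH, MOMCl, DMF, 0 → 23 °C
Reagents that add atoms: chloromethyl methyl ether 2 (MOMCl), COCCl
Why: Williamson-type O-alkylation of the three phenoxides installs the acetal groups that later direct the metalation; no stereocentre is formed.

Step 2
Reactants: 4 1-(3,5-dihydroxyphenyl)ethan-1-one; 5 tert-butyldimethylsilyl chloride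
Product: 6 1-[3,5-bis(tert-butyldimethylsilyloxy)phenyl]ethan-1-one
Conditions: TBSCl, imidazole, DMF, 23 °C
Reagents that add atoms: tert-butyldimethylsilyl chloride 5 (TBSCl), CC(C)(C)[Si](C)(C)Cl
Why: Imidazole-promoted silyl ether formation gives phenol protection that survives organolithium and MOM-cleavage conditions and falls to fluoride; no stereocentre is formed.

Step 3
Reactants: 7 4-bromobenzene-1,3-diol; 5 tert-butyldimethylsilyl chloride
Product: 8 1-bromo-2,4-bis(tert-butyldimethylsilyloxy)benzene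
Conditions: TBSCl, imidazole, DMF, 23 °C
Reagents that add atoms: tert-butyldimethylsilyl chloride 5 (TBSCl), CC(C)(C)[Si](C)(C)Cl
Why: Same silyl ether formation as step 2, here on the ring A precursor; no stereocentre is formed.

Step 4
Reactants: 6 1-[3,5-bis(tert-butyldimethylsilyloxy)phenyl]ethan-1-one; 8 1-bromo-2,4-bis(tert-butyldimethylsilyloxy)benzene
Product: 9 1-[3,5-bis(tert-butyldimethylsilyloxy)phenyl]-2-[2,4-bis(tert-butyldimethylsilyloxy)phenyl]ethan-1-one (fragment 2)
Conditions: Pd(OAc)2 (2 mol%), XPhos (4 mol%), K3PO4, toluene, 90 °C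
Reagents that add atoms: none
Why: Palladium-catalysed α-arylation of the methyl ketone enolate (Buchwald–Hartwig type) stops at monoarylation with the bulky biarylphosphine and the ortho-substituted bromide, and the weak phosphate base spares the aryl silyl ethers; no stereocentre is formed.

Step 5
Reactants: 3 (E)-1,3-bis(methoxymethoxy)-5-{2-[4-(methoxymethoxy)phenyl]ethenyl}benzene; 9 1-[3,5-bis(tert-butyldimethylsilyloxy)phenyl]-2-[2,4-bis(tert-butyldimethylsilyloxy)phenyl]ethan-1-one
Product: 12 triarylethylene 2-{1-[3,5-bis(tert-butyldimethylsilyloxy)phenyl]-2-[2,4-bis(tert-butyldimethylsilyloxy)phenyl]ethenyl}-1,3-bis(methoxymethoxy)-5-[(E)-2-(4-(methoxymethoxy)phenyl)ethenyl]benzene (E/Z mixture at the new alkene), via aryllithium 10 (not isolated), via lithium alkoxide 11 (not isolated)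
Conditions: 3, n-BuLi, THF, −20 °C; add to 9, LaCl3·2LiCl, THF, −78 °C; then MsCl, Et3N, −78 → 23 °C
Reagents that add atoms: none
Why: Directed ortho-metalation occurs only at the ring C carbon flanked by both MOM ethers, the aryllithium adds 1,2 to the ketone (the lanthanum salt suppresses enolisation), and mesylation of the tertiary bis-benzylic alkoxide triggers E1 elimination to the conjugated triarylethylene under basic conditions; no stereocentre is formed.

Step 6
Reactants: 12 tri-MOM tetra-TBS triarylethylene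
Product: 14 triol 2-{1-[3,5-bis(tert-butyldimethylsilyloxy)phenyl]-2-[2,4-bis(tert-butyldimethylsilyloxy)phenyl]ethenyl}-5-[(E)-2-(4-hydroxyphenyl)ethenyl]benzene-1,3-diol (E/Z mixture at the triaryl alkene), via tris(trimethylsilyl) ether 13 (not isolated)
Conditions: TMSOTf, 2,2'-bipyridyl, CH2Cl2, 0 → 23 °C; then H2O, NaHCO3 (argon; product filtered through Et3N-washed silica)
Reagents that add atoms: none
Why: Non-protic acetal cleavage by the bipyridyl-buffered silyl triflate turns each aryl MOM ether into an aryl TMS ether that hydrolyses on the bicarbonate quench, so no Brønsted acid meets the electron-rich alkene (which would close the ring racemically) and the TBS ethers stay; no stereocentre is formed.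

Step 7
Reactants: 14 triarylethylene triol
Product: 16 target 4-[(2S,3S)-3-(3,5-dihydroxyphenyl)-4-hydroxy-6-[(E)-2-(4-hydroxyphenyl)ethenyl]-2,3-dihydro-1-benzofuran-2-yl]benzene-1,3-diol, via tetra-TBS dihydrobenzofuran 15 (not isolated)
Conditions: IDPi acid (imidodiphosphorimidate of the required handedness, from two like-configured 3,3'-diaryl-BINOL units with two P=N–SO2CF3 groups, 5 mol%), toluene, −40 °C; then TBAF, AcOH, THF, 0 → 23 °C
Reagents that add atoms: none
Why: Proposed new method: a catalytic asymmetric intramolecular hydroalkoxylation in which the confined chiral acid protonates the diaryl-substituted alkene carbon (future C3) face-selectively inside a contact ion pair, fixing C3 as S and leaving a 2,4-bis(silyloxy)benzylic cation at C2 that is captured by one of the two equivalent flanking phenol oxygens of ring C anti to the C3 aryl group, so the O1–C2 bond closes the ring as the 2,3-trans (2S,3S) isomer (also the thermodynamic isomer, since C2–O ionisation is reversible); the E and Z isomers of 14 converge because reversible protonation at the CH carbon interconverts them, and the bulky silyl ethers on ring A disfavour closure by a ring A oxygen; the closest known reactions are IDPi-catalysed asymmetric intramolecular hydroalkoxylation of alkenes, chiral phosphoric acid 1,6-additions to para-quinone methides generated from para-hydroxystyrenes, and the racemic acid-mediated quinone methide closure of ortho-hydroxystilbenes to 2-aryl-2,3-dihydrobenzofurans; buffered fluoride then removes the four TBS groups without touching the stereocentres.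

## Compound list

1 | resveratrol, (E)-5-[2-(4-hydroxyphenyl)ethenyl]benzene-1,3-diol | Oc1ccc(/C=C/c2cc(O)cc(O)c2)cc1 | starting material
2 | chloromethyl methyl ether | COCCl | starting material
3 | (E)-1,3-bis(methoxymethoxy)-5-{2-[4-(methoxymethoxy)phenyl]ethenyl}benzene | COCOc1ccc(/C=C/c2cc(OCOC)cc(OCOC)c2)cc1 | intermediate
4 | 1-(3,5-dihydroxyphenyl)ethan-1-one | CC(=O)c1cc(O)cc(O)c1 | starting material
5 | tert-butyldimethylsilyl chloride | CC(C)(C)[Si](C)(C)Cl | starting material
6 | 1-[3,5-bis(tert-butyldimethylsilyloxy)phenyl]ethan-1-one | CC(=O)c1cc(O[Si](C)(C)C(C)(C)C)cc(O[Si](C)(C)C(C)(C)C)c1 | intermediate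
7 | 4-bromobenzene-1,3-diol | Oc1ccc(Br)c(O)c1 | starting material
8 | 1-bromo-2,4-bis(tert-butyldimethylsilyloxy)benzene | CC(C)(C)[Si](C)(C)Oc1ccc(Br)c(O[Si](C)(C)C(C)(C)C)c1 | intermediate
9 | 1-[3,5-bis(tert-butyldimethylsilyloxy)phenyl]-2-[2,4-bis(tert-butyldimethylsilyloxy)phenyl]ethan-1-one | O=C(Cc1ccc(O[Si](C)(C)C(C)(C)C)cc1O[Si](C)(C)C(C)(C)C)c1cc(O[Si](C)(C)C(C)(C)C)cc(O[Si](C)(C)C(C)(C)C)c1 | intermediate
10 | {2,6-bis(methoxymethoxy)-4-[(E)-2-(4-(methoxymethoxy)phenyl)ethenyl]phenyl}lithium | [Li]c1c(OCOC)cc(/C=C/c2ccc(OCOC)cc2)cc1OCOC | intermediate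
11 | lithium 1-{2,6-bis(methoxymethoxy)-4-[(E)-2-(4-(methoxymethoxy)phenyl)ethenyl]phenyl}-1-[3,5-bis(tert-butyldimethylsilyloxy)phenyl]-2-[2,4-bis(tert-butyldimethylsilyloxy)phenyl]ethan-1-olate (racemic) | [Li+].[O-]C(Cc1ccc(O[Si](C)(C)C(C)(C)C)cc1O[Si](C)(C)C(C)(C)C)(c1cc(O[Si](C)(C)C(C)(C)C)cc(O[Si](C)(C)C(C)(C)C)c1)c1c(OCOC)cc(/C=C/c2ccc(OCOC)cc2)cc1OCOC | intermediate
12 | 2-{1-[3,5-bis(tert-butyldimethylsilyloxy)phenyl]-2-[2,4-bis(tert-butyldimethylsilyloxy)phenyl]ethenyl}-1,3-bis(methoxymethoxy)-5-[(E)-2-(4-(methoxymethoxy)phenyl)ethenyl]benzene (E/Z mixture at the triaryl alkene, left open in the SMILES) | COCOc1ccc(/C=C/c2cc(OCOC)c(C(=Cc3ccc(O[Si](C)(C)C(C)(C)C)cc3O[Si](C)(C)C(C)(C)C)c3cc(O[Si](C)(C)C(C)(C)C)cc(O[Si](C)(C)C(C)(C)C)c3)c(OCOC)c2)cc1 | intermediate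
13 | tris(trimethylsilyl) ether of 14 (ring C 1,3-bis(trimethylsilyloxy), ring D 4-trimethylsilyloxy; E/Z mixture at the triaryl alkene) | C[Si](C)(C)Oc1ccc(/C=C/c2cc(O[Si](C)(C)C)c(C(=Cc3ccc(O[Si](C)(C)C(C)(C)C)cc3O[Si](C)(C)C(C)(C)C)c3cc(O[Si](C)(C)C(C)(C)C)cc(O[Si](C)(C)C(C)(C)C)c3)c(O[Si](C)(C)C)c2)cc1 | intermediate
14 | 2-{1-[3,5-bis(tert-butyldimethylsilyloxy)phenyl]-2-[2,4-bis(tert-butyldimethylsilyloxy)phenyl]ethenyl}-5-[(E)-2-(4-hydroxyphenyl)ethenyl]benzene-1,3-diol (E/Z mixture at the triaryl alkene) | Oc1ccc(/C=C/c2cc(O)c(C(=Cc3ccc(O[Si](C)(C)C(C)(C)C)cc3O[Si](C)(C)C(C)(C)C)c3cc(O[Si](C)(C)C(C)(C)C)cc(O[Si](C)(C)C(C)(C)C)c3)c(O)c2)cc1 | intermediate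
15 | (2S,3S)-2-[2,4-bis(tert-butyldimethylsilyloxy)phenyl]-3-[3,5-bis(tert-butyldimethylsilyloxy)phenyl]-6-[(E)-2-(4-hydroxyphenyl)ethenyl]-2,3-dihydro-1-benzofuran-4-ol (2,3-trans) | Oc1ccc(/C=C/c2cc(O)c3c(c2)O[C@H](c2ccc(O[Si](C)(C)C(C)(C)C)cc2O[Si](C)(C)C(C)(C)C)[C@H]3c2cc(O[Si](C)(C)C(C)(C)C)cc(O[Si](C)(C)C(C)(C)C)c2)cc1 | intermediate
16 | 4-[(2S,3S)-3-(3,5-dihydroxyphenyl)-4-hydroxy-6-[(E)-2-(4-hydroxyphenyl)ethenyl]-2,3-dihydro-1-benzofuran-2-yl]benzene-1,3-diol (2,3-trans) | Oc1ccc(/C=C/c2cc(O)c3c(c2)O[C@H](c2ccc(O)cc2O)[C@H]3c2cc(O)cc(O)c2)cc1 | target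

## Step count and risks

Total step count: 7. Longest linear sequence: 5 steps (step 2 or 3, then 4, 5, 6, 7).

The three steps most likely to fail, with fallbacks:

Step 7, the new asymmetric ring closure. The risks are low enantioselectivity, acid-induced ionisation of the free 4-hydroxystilbene, and silyl migration. The fallback sets out from 14 and comes back to the route at 15. Compound 14 is treated with an achiral acid (diphenyl phosphate, 10 mol%, CH2Cl2, 0 °C), which is the known acid-mediated quinone-methide-type closure of ortho-hydroxystilbenes. This gives the trans-dihydrobenzofuran as a racemate, that is 15 together with its mirror image, the (2R,3R)-dihydrobenzofuran F1. The two are separated by preparative chiral SFC on an amylose-type phase, and 15 then goes through the fluoride stage of step 7 to give 16.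

Step 5, the metalation, addition and elimination. The risks are butyllithium adding to the stilbene, enolisation of the deoxybenzoin 9, and a sluggish elimination. The fallback replaces the carbonyl addition by a cross-coupling; it sets out from 3 and 9 and comes back at 12. Compound 3 is lithiated as before and quenched with 2-isopropoxy-4,4,5,5-tetramethyl-1,3,2-dioxaborolane to give the aryl pinacol boronate F2. Ketone 9 is converted with KN(SiMe3)2 and PhNTf2 (THF, −78 °C) into the (Z)-enol triflate F3. Suzuki–Miyaura coupling of the two (Pd(OAc)2, SPhos, K3PO4, THF/H2O, 50 °C) gives 12 as a single alkene isomer.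

Step 6, the MOM removal. The risks are incomplete cleavage of the two hindered ring C acetals and adventitious acid closing the ring of 14 racemically. The fallback changes the protecting group on fragment 1 to one that leaves under near-neutral conditions; it sets out from 1 and 9 and comes back at 14. Resveratrol 1 is treated with ethyl vinyl ether and PPTS (CH2Cl2, 23 °C) to give the tris(1-ethoxyethyl) ether F4, a mixture of acetal diastereomers. This is lithiated as in step 5 to the aryllithium F5, added to 9 to give the lithium alkoxide F6, and eliminated in the same flask with MsCl and Et3N to the triarylethylene F7. Acetal exchange with PPTS (cat.) in MeOH at 23 °C, too weakly acidic to protonate the alkene, then gives 14.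

## Further compounds

F1 | step 7 | (2R,3R)-2-[2,4-bis(tert-butyldimethylsilyloxy)phenyl]-3-[3,5-bis(tert-butyldimethylsilyloxy)phenyl]-6-[(E)-2-(4-hydroxyphenyl)ethenyl]-2,3-dihydro-1-benzofuran-4-ol (mirror image of 15) | Oc1ccc(/C=C/c2cc(O)c3c(c2)O[C@@H](c2ccc(O[Si](C)(C)C(C)(C)C)cc2O[Si](C)(C)C(C)(C)C)[C@@H]3c2cc(O[Si](C)(C)C(C)(C)C)cc(O[Si](C)(C)C(C)(C)C)c2)cc1
F2 | step 5 | 2-{2,6-bis(methoxymethoxy)-4-[(E)-2-(4-(methoxymethoxy)phenyl)ethenyl]phenyl}-4,4,5,5-tetramethyl-1,3,2-dioxaborolane | COCOc1ccc(/C=C/c2cc(OCOC)c(B3OC(C)(C)C(C)(C)O3)c(OCOC)c2)cc1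
F3 | step 5 | (Z)-1-[3,5-bis(tert-butyldimethylsilyloxy)phenyl]-2-[2,4-bis(tert-butyldimethylsilyloxy)phenyl]ethenyl trifluoromethanesulfonate | O=S(=O)(O/C(=C\c1ccc(O[Si](C)(C)C(C)(C)C)cc1O[Si](C)(C)C(C)(C)C)c1cc(O[Si](C)(C)C(C)(C)C)cc(O[Si](C)(C)C(C)(C)C)c1)C(F)(F)F
F4 | step 6 | (E)-1,3-bis(1-ethoxyethoxy)-5-{2-[4-(1-ethoxyethoxy)phenyl]ethenyl}benzene (acetal centres unassigned, diastereomer mixture) | CCOC(C)Oc1ccc(/C=C/c2cc(OC(C)OCC)cc(OC(C)OCC)c2)cc1
F5 | step 6 | {2,6-bis(1-ethoxyethoxy)-4-[(E)-2-(4-(1-ethoxyethoxy)phenyl)ethenyl]phenyl}lithium | [Li]c1c(OC(C)OCC)cc(/C=C/c2ccc(OC(C)OCC)cc2)cc1OC(C)OCC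
F6 | step 6 | lithium 1-{2,6-bis(1-ethoxyethoxy)-4-[(E)-2-(4-(1-ethoxyethoxy)phenyl)ethenyl]phenyl}-1-[3,5-bis(tert-butyldimethylsilyloxy)phenyl]-2-[2,4-bis(tert-butyldimethylsilyloxy)phenyl]ethan-1-olate | [Li+].[O-]C(Cc1ccc(O[Si](C)(C)C(C)(C)C)cc1O[Si](C)(C)C(C)(C)C)(c1cc(O[Si](C)(C)C(C)(C)C)cc(O[Si](C)(C)C(C)(C)C)c1)c1c(OC(C)OCC)cc(/C=C/c2ccc(OC(C)OCC)cc2)cc1OC(C)OCC
F7 | step 6 | 2-{1-[3,5-bis(tert-butyldimethylsilyloxy)phenyl]-2-[2,4-bis(tert-butyldimethylsilyloxy)phenyl]ethenyl}-1,3-bis(1-ethoxyethoxy)-5-[(E)-2-(4-(1-ethoxyethoxy)phenyl)ethenyl]benzene (E/Z mixture at the triaryl alkene) | CCOC(C)Oc1ccc(/C=C/c2cc(OC(C)OCC)c(C(=Cc3ccc(O[Si](C)(C)C(C)(C)C)cc3O[Si](C)(C)C(C)(C)C)c3cc(O[Si](C)(C)C(C)(C)C)cc(O[Si](C)(C)C(C)(C)C)c3)c(OC(C)OCC)c2)cc1
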